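**Strategy.** The 6-hydroxy/15-formyl pair (O6 on C6, CHO on C4, both flanking C5) is a masked 1,4-dialdehyde and is carried as one 2,5-dimethoxytetrahydrofuran fused to ring A (C4–C15–O–C6–C5). Ring A is made by an enantioselective Diels–Alder reaction; C10 is completed by two regiospecific enolate alkylations. In the key step the acetal is ionized at C6 and the cyclic oxocarbenium ion is captured by C7 of a 2-(alkoxycarbonyl)allylsilane tethered through C10–C9–C8. One C6–C7 bond closes ring B (C5–C6–C7–C8–C9–C10), sets C6 and C7, and unveils the C11(=C13)–C12 acrylate; the 8α-ester is already in place and C1 is reduced afterwards.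

Key step: step 13

Remark 1: names use the eudesmane locants of the target (C1–C15); α/β are the faces of the target decalin, β being the face of the C10 methyl group.
Remark 2: the acetal carbons C6/C15 of 5–24 form as epimer mixtures of no consequence (both are later ionized or hydrolysed) and are drawn without configuration; 25 and 26 are written as open 6-hydroxy-15-aldehydes although they may equilibrate with the 6,15-lactol.

Step 1
Reactants: 1 methyl vinyl ketone
Product: 2 2-(tert-butyldimethylsilyloxy)buta-1,3-diene
Conditions: TBSOTf, Et3N, Et2O, 0 °C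
Reagents that add atoms: tert-butyldimethylsilyl triflate, CC(C)(C)[Si](C)(C)OS(=O)(=O)C(F)(F)F
Why: Silyl enol ether formation at the only enolizable position of the enone should give the 2-silyloxy diene.

Step 2
Reactants: 2 2-(tert-butyldimethylsilyloxy)buta-1,3-diene; 3 (E)-4,4-dimethoxybut-2-enal
Product: 4 (1R,6R)-4-(tert-butyldimethylsilyloxy)-6-(dimethoxymethyl)cyclohex-3-ene-1-carbaldehyde
Conditions: chiral oxazaborolidinium triflimide [from the (S)-α,α-diphenylprolinol-derived B-(o-tolyl)oxazaborolidine and Tf2NH] (15 mol%), CH2Cl2, −78 to −40 °C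
Reagents that add atoms: none
Why: Enantioselective Diels–Alder reaction of a 2-silyloxydiene with a Lewis-acid-activated enal, in which the trans C4/C5 relationship is transferred stereospecifically from the (E)-dienophile and the absolute configuration is set by the catalyst (its antipode is used if the facial sense proves opposite), while regio- and endo/exo-selectivity are without consequence because both carbonyl carbons later become equivalent acetal carbons.

Step 3
Reactants: 4 (1R,6R)-4-(tert-butyldimethylsilyloxy)-6-(dimethoxymethyl)cyclohex-3-ene-1-carbaldehyde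
Product: 6 trans-fused enone bis-acetal (1,3-dimethoxy-1,3,3a,7a-tetrahydroisobenzofuran-5(4H)-one), via bis-acetal silyl enol ether 5 (not isolated)
Conditions: PPTS (10 mol%), CH2Cl2, 0 °C to rt; then Pd(OAc)2 (1.05 equiv), MeCN, rt
Reagents that add atoms: none
Why: Acid-catalysed isomerization of the 1,4-aldehyde–acetal to the 2,5-dimethoxytetrahydrofuran (trans fusion retained, C4 and C5 are not epimerized) followed by Saegusa oxidation of the regiodefined silyl enol ether should give the C2=C3 enone, which blocks C2 for the C10 alkylations.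

Step 4
Reactants: 6 trans-fused enone bis-acetal; 7 1-(benzyloxy)-3-iodopropane
Product: 8 C10-(3-benzyloxypropyl) enone bis-acetal
Conditions: LDA, THF, −78 °C; then 7, DMPU, −78 to −20 °C
Reagents that add atoms: none
Why: Kinetic α′-deprotonation of the cyclohexenone at its only α-CH2 (C10) and SN2 alkylation of the cross-conjugated lithium dienolate install the C9–C8–C7 chain regiospecifically; the new C10 configuration is irrelevant because C10 is enolized again.

Step 5
Reactants: 8 C10-(3-benzyloxypropyl) enone bis-acetal
Product: 9 C10-quaternary enone bis-acetal (10β-methyl)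
Conditions: LDA, THF, −78 °C; then MeI, −78 to −40 °C
Reagents that add atoms: iodomethane, CI
Why: Second α′-enolate alkylation creates the quaternary C10; methyl iodide should add axially on the β face, anti to the axial H5 of the rigid trans-fused bicycle (stereoelectronic control), so the methyl becomes β and the chain α (trans to C6).

Step 6
Reactants: 9 C10-quaternary enone bis-acetal (10β-methyl)
Product: 10 saturated hydroxy ketone bis-acetal
Conditions: H2 (1 atm), 10% Pd/C, EtOAc/EtOH, rt
Reagents that add atoms: none
Why: Catalytic hydrogenation saturates the C2=C3 enone double bond and hydrogenolyses the benzyl ether in one operation without touching the ketone or the acetals.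

Step 7
Reactants: 10 saturated hydroxy ketone bis-acetal
Product: 11 keto aldehyde bis-acetal
Conditions: TEMPO (10 mol%), PhI(OAc)2, CH2Cl2, rt
Reagents that add atoms: none
Why: TEMPO-catalysed oxidation of the only (primary) hydroxyl group should stop at the C7 aldehyde.

Step 8
Reactants: 12 allyl (triphenylphosphoranylidene)acetate (2 equiv); 13 (iodomethyl)trimethylsilane
Product: 15 allyl 2-(triphenylphosphoranylidene)-3-(trimethylsilyl)propanoate, via phosphonium iodide 14 (not isolated)
Conditions: EtOAc, reflux
Reagents that add atoms: none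
Why: C-Alkylation of the stabilized ylide followed by transylidation with the second equivalent of 12 gives the α-(silylmethyl) phosphorane.

Step 9
Reactants: 11 keto aldehyde bis-acetal; 15 allyl 2-(triphenylphosphoranylidene)-3-(trimethylsilyl)propanoate
Product: 17 (8S)-O-anilino allylsilane ester, via alpha-aminoxy aldehyde 16 (not isolated)
Conditions: nitrosobenzene, D-proline (20 mol%), DMSO, rt; then 15, CH2Cl2, 0 °C to rt
Reagents that add atoms: nitrosobenzene, O=Nc1ccccc1
Why: Proline-catalysed enamine α-aminoxylation sets C8 under catalyst control (D-proline for the 8S, later 8α, oxygen) and the labile aldehyde is trapped at once by Wittig olefination with the stabilized ylide, which places C8 trans to the ester and builds the β-(alkoxycarbonyl)allylsilane.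

Step 10
Reactants: 17 (8S)-O-anilino allylsilane ester
Product: 18 (8S)-allylic alcohol
Conditions: Zn dust, AcOH/THF, rt
Reagents that add atoms: none
Why: Reductive N–O cleavage of the O-alkyl-N-phenylhydroxylamine liberates the C8 alcohol without affecting the allylsilane, the esters or the acetals.

Step 11
Reactants: 19 2-(hydroxymethyl)acrylic acid
Product: 21 2-[(tert-butyldimethylsilyloxy)methyl]acrylic acid, via bis-silyl derivative 20 (not isolated)
Conditions: TBSCl (2.2 equiv), imidazole, DMF, rt; then AcOH/THF/H2O, rt
Reagents that add atoms: tert-butyldimethylsilyl chloride, CC(C)(C)[Si](C)(C)Cl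
Why: Exhaustive silylation followed by selective hydrolysis of the far more labile silyl ester leaves the primary silyl ether (standard protection of a hydroxy acid).

Step 12
Reactants: 18 (8S)-allylic alcohol; 21 2-[(tert-butyldimethylsilyloxy)methyl]acrylic acid
Product: 22 8-O-acylated allylsilane bis-acetal
Conditions: DIC, DMAP (20 mol%), CH2Cl2, 0 °C to rt
Reagents that add atoms: none
Why: Steglich esterification acylates the only free hydroxyl group (C8–OH), so the final 8α-ester is in place before ring closure.

Step 13
Reactants: 22 8-O-acylated allylsilane bis-acetal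
Product: 23 tricyclic 1-ketone (ring B closed; 6,15-methyl acetal)
Conditions: TMSOTf (0.3 equiv), 2,6-di-tert-butyl-4-methylpyridine (0.1 equiv), CH2Cl2, −78 to −40 °C
Reagents that add atoms: none
Why: TMSOTf ionizes the C6–OMe bond of the 2,5-dimethoxytetrahydrofuran to the endocyclic oxocarbenium ion C6=O+–C15, which is attacked by C7 of the β-(allyloxycarbonyl)allylsilane in an anti-SE2′ process that expels Me3SiOMe and regenerates the promoter; the closest known reaction type is the intramolecular Hosomi–Sakurai allylation of acetals and lactol ethers with 2-(alkoxycarbonyl)allylsilanes. Ring B (C5–C6–C7–C8–C9–C10) closes by C6–C7 bond formation in a 6-exo-trig mode (oxocarbenium oxygen and the C11=C13 π bond both exocyclic) through a chair that is already the trans-decalin, because C9 (α) and C6 (β) are both equatorial on ring A. C6 is controlled by the tetrahydrofuran tether: O6 stays bonded to C15 on the α (equatorial) side, so C7 can only add to the face that makes H6 β. C7 is controlled by C8 through A(1,3) strain: H8 eclipses the cis CH2SiMe3 group, C6 arrives on the alkene face that carries C9 and is anti to the 8α-acyloxy group, and the acrylate ends β (H7 α, all three ring B substituents equatorial). The step needs site selectivity between the two acetal carbons and chemoselectivity over the C1 ketone and the acrylates: both oxocarbenium ions form reversibly, but only the C6 ion can be reached by C7 through a six-membered chair (the C15 ion would require a seven-membered ring), and the ion is far more electrophilic than any other site.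

Step 14
Reactants: 23 tricyclic 1-ketone
Product: 24 tricyclic 1β-alcohol
Conditions: NaBH4, CeCl3·7H2O, MeOH, −78 °C
Reagents that add atoms: none
Why: Luche-type 1,2-reduction of the C1 ketone, with hydride adding axially from the α face away from the adjacent axial C10 methyl, should give the equatorial 1β-alcohol and leave the esters and both 2-substituted acrylates untouched.

Step 15
Reactants: 24 tricyclic 1β-alcohol
Product: 25 allyl ester of the target acid
Conditions: AcOH/THF/H2O (3:1:1), 40 °C
Reagents that add atoms: water, O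
Why: Mild acid hydrolysis cleaves the 2-methoxytetrahydrofuran (cyclic acetal) to the 6-hydroxy-15-aldehyde and removes the primary silyl ether, while the allyl ester prevents lactonization onto O6 and the equatorial 4α-formyl group is the thermodynamic epimer.

Step 16
Reactants: 25 allyl ester of the target acid
Product: 26 target CNP0599450.1
Conditions: Pd(PPh3)4 (5 mol%), N-methylaniline, THF, rt
Reagents that add atoms: none
Why: Palladium(0)-catalysed allyl transfer (Tsuji–Trost-type deallylation) to the amine releases the carboxylic acid under neutral conditions that spare the γ-hydroxy acid, the aldehyde and both acrylate units.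

**Compound list**

1 | methyl vinyl ketone (but-3-en-2-one) | C=CC(C)=O | starting material
2 | 2-(tert-butyldimethylsilyloxy)buta-1,3-diene | C=CC(=C)O[Si](C)(C)C(C)(C)C | intermediate
3 | (E)-4,4-dimethoxybut-2-enal (fumaraldehyde mono(dimethyl acetal)) | COC(OC)/C=C/C=O | starting material
4 | (1R,6R)-4-(tert-butyldimethylsilyloxy)-6-(dimethoxymethyl)cyclohex-3-ene-1-carbaldehyde (trans; ring C1 = target C4, ring C6 = target C5) | O=C[C@@H]1CC=C(O[Si](C)(C)C(C)(C)C)C[C@H]1C(OC)OC | intermediate
5 | trans-fused 5-(tert-butyldimethylsilyloxy)-1,3-dimethoxy-1,3,3a,4,7,7a-hexahydroisobenzofuran (H-3a α = H5, H-7a β = H4; acetal carbons epimeric) | COC1OC(OC)[C@@H]2CC(O[Si](C)(C)C(C)(C)C)=CC[C@@H]12 | intermediate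
6 | trans-fused 1,3-dimethoxy-1,3,3a,7a-tetrahydroisobenzofuran-5(4H)-one (C5=O is C1, C6=C7 is C2=C3, C4H2 is C10) | COC1OC(OC)[C@@H]2CC(=O)C=C[C@@H]12 | intermediate
7 | 1-(benzyloxy)-3-iodopropane | ICCCOCc1ccccc1 | starting material
8 | 6 carrying a 3-(benzyloxy)propyl group at C10 (β/axial epimer drawn; either epimer serves) | COC1OC(OC)[C@@H]2[C@H](CCCOCc3ccccc3)C(=O)C=C[C@@H]12 | intermediate
9 | 6 carrying 10β-methyl and 10α-[3-(benzyloxy)propyl] (quaternary C10) | COC1OC(OC)[C@@H]2[C@@](C)(CCCOCc3ccccc3)C(=O)C=C[C@@H]12 | intermediate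
10 | saturated C1 ketone with 10β-methyl and 10α-(3-hydroxypropyl), bis-acetal | COC1OC(OC)[C@@H]2[C@@](C)(CCCO)C(=O)CC[C@@H]12 | intermediate
11 | saturated C1 ketone with 10β-methyl and 10α-(3-oxopropyl) (C7 aldehyde), bis-acetal | COC1OC(OC)[C@@H]2[C@@](C)(CCC=O)C(=O)CC[C@@H]12 | intermediate
12 | allyl (triphenylphosphoranylidene)acetate | C=CCOC(=O)C=P(c1ccccc1)(c1ccccc1)c1ccccc1 | starting material
13 | (iodomethyl)trimethylsilane | C[Si](C)(C)CI | starting material
14 | [1-(allyloxycarbonyl)-2-(trimethylsilyl)ethyl]triphenylphosphonium iodide | C=CCOC(=O)C(C[Si](C)(C)C)[P+](c1ccccc1)(c1ccccc1)c1ccccc1.[I-] | intermediate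
15 | allyl 2-(triphenylphosphoranylidene)-3-(trimethylsilyl)propanoate | C=CCOC(=O)C(C[Si](C)(C)C)=P(c1ccccc1)(c1ccccc1)c1ccccc1 | intermediate
16 | 11 with an (S)-anilinooxy group at C8 (α to the C7 aldehyde) | COC1OC(OC)[C@@H]2[C@@](C)(C[C@H](ONc3ccccc3)C=O)C(=O)CC[C@@H]12 | intermediate
17 | allyl (Z)-enoate with C7=C11, CH2SiMe3 on C11 cis to C8 (ester trans), (8S)-ONHPh, C1 ketone, bis-acetal | COC1OC(OC)[C@@H]2[C@@](C)(C[C@H](ONc3ccccc3)/C=C(\C[Si](C)(C)C)C(=O)OCC=C)C(=O)CC[C@@H]12 | intermediate
18 | as 17 with free (8S)-hydroxyl | COC1OC(OC)[C@@H]2[C@@](C)(C[C@H](O)/C=C(\C[Si](C)(C)C)C(=O)OCC=C)C(=O)CC[C@@H]12 | intermediate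
19 | 2-(hydroxymethyl)acrylic acid | C=C(CO)C(=O)O | starting material
20 | tert-butyldimethylsilyl 2-[(tert-butyldimethylsilyloxy)methyl]acrylate | C=C(CO[Si](C)(C)C(C)(C)C)C(=O)O[Si](C)(C)C(C)(C)C | intermediate
21 | 2-[(tert-butyldimethylsilyloxy)methyl]acrylic acid | C=C(CO[Si](C)(C)C(C)(C)C)C(=O)O | intermediate
22 | as 18 with O8 esterified by 2-[(tert-butyldimethylsilyloxy)methyl]acrylic acid | COC1OC(OC)[C@@H]2[C@@](C)(C[C@H](OC(=O)C(=C)CO[Si](C)(C)C(C)(C)C)/C=C(\C[Si](C)(C)C)C(=O)OCC=C)C(=O)CC[C@@H]12 | intermediate
23 | trans-decalin with C1 ketone, 10β-Me, 5α-H, 4β-H, O6 (α) bridged to C15 as methyl acetal, 7β-C(=CH2)CO2allyl, 8α-O-acyl (silyl-protected) | C=C(CO[Si](C)(C)C(C)(C)C)C(=O)O[C@H]1C[C@]2(C)[C@H]3[C@@H](OC(OC)[C@@H]3CCC2=O)[C@@H]1C(=C)C(=O)OCC=C | intermediate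
24 | as 23 with 1β-hydroxyl | C=C(CO[Si](C)(C)C(C)(C)C)C(=O)O[C@H]1C[C@]2(C)[C@H]3[C@@H](OC(OC)[C@@H]3CC[C@H]2O)[C@@H]1C(=C)C(=O)OCC=C | intermediate
25 | allyl ester of the target acid (1β-OH, 4α-CHO, 6α-OH, 8α-O-[2-(hydroxymethyl)acryloyl]) | C=C(CO)C(=O)O[C@H]1C[C@]2(C)[C@@H]([C@@H](O)[C@@H]1C(=C)C(=O)OCC=C)[C@H](C=O)CC[C@H]2O | intermediate
26 | CNP0599450.1 | C=C(CO)C(=O)O[C@H]1C[C@]2(C)[C@@H]([C@@H](O)[C@@H]1C(=C)C(=O)O)[C@H](C=O)CC[C@H]2O | target

**Count.** Total: 16 steps. Longest linear sequence: 14 steps (steps 1–7, 9, 10, 12–16).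

**Steps most likely to fail**

Step 13 (ring B closure). Ionization at C15 followed by proton loss to a dihydrofuran, or protodesilylation, may outrun C–C bond formation by the ester-deactivated allylsilane. Fallback: from 22 the bis-acetal is hydrolysed (LiBF4, wet MeCN) to the keto dialdehyde F1. Its C6 aldehyde is then allylated intramolecularly with Me2AlCl at −78 °C (carbonyl Hosomi–Sakurai reaction; chair with the complexed oxygen equatorial to avoid the axial C10 methyl; six-membered closure at C6 preferred over seven-membered closure at C15). The new O6 adds to C15 to give the lactol F2, which PPTS/MeOH converts into 23.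

Step 5 (methylation at C10). The facial selectivity of the second enolate alkylation may be poor or inverted (electrophile entering syn to H5). Fallback: from 6 the order of the two C–C bond formations is exchanged, since the group that enters last defines C10. LDA/MeI gives the C10-methyl enone F3, and the chain is then introduced last with 7, coming back at 9; if needed the C10 epimers of 9 are separated there.

Step 2 (Diels–Alder reaction). Facial discrimination may be low, or the cationic boron catalyst may ionize the dimethyl acetal of 3. Fallback: from 2, an auxiliary-controlled Diels–Alder reaction with di-(+)-menthyl fumarate (Et2AlCl, toluene, −40 °C; menthyl antipode chosen for the 1R,2R series) gives the dimenthyl diester F4. LiAlH4 reduction gives the diol F5 and Swern oxidation the dialdehyde F6. HC(OMe)3/PPTS in CH2Cl2 closes the bis-acetal, coming back at 5 (then Saegusa oxidation as in step 3).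

Further compounds
F1 | step 13 | keto dialdehyde from 22 (C6 and C15 aldehydes free, trans on C5/C4) | O=C[C@H]1[C@H](C=O)CCC(=O)[C@]1(C)C[C@H](OC(=O)C(=C)CO[Si](C)(C)C(C)(C)C)/C=C(\C[Si](C)(C)C)C(=O)OCC=C
F2 | step 13 | 6,15-lactol analogue of 23 (OH in place of OMe at C15) | C=C(CO[Si](C)(C)C(C)(C)C)C(=O)O[C@H]1C[C@]2(C)[C@H]3[C@@H](OC(O)[C@@H]3CCC2=O)[C@@H]1C(=C)C(=O)OCC=C
F3 | step 5 | C10-methyl enone bis-acetal (6 methylated at C10, α-methyl epimer drawn) | COC1OC(OC)[C@@H]2[C@@H](C)C(=O)C=C[C@@H]12
F4 | step 2 | bis[(1S,2R,5S)-menthyl] (1R,2R)-4-(tert-butyldimethylsilyloxy)cyclohex-4-ene-1,2-dicarboxylate | C[C@H]1CC[C@@H]([C@H](C1)OC(=O)[C@@H]2CC=C(O[Si](C)(C)C(C)(C)C)C[C@H]2C(=O)O[C@H]3C[C@@H](C)CC[C@@H]3C(C)C)C(C)C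
F5 | step 2 | [(1R,2R)-4-(tert-butyldimethylsilyloxy)cyclohex-4-ene-1,2-diyl]dimethanol | OC[C@@H]1CC=C(O[Si](C)(C)C(C)(C)C)C[C@H]1CO
F6 | step 2 | (1R,2R)-4-(tert-butyldimethylsilyloxy)cyclohex-4-ene-1,2-dicarbaldehyde | O=C[C@@H]1CC=C(O[Si](C)(C)C(C)(C)C)C[C@H]1C=O
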